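## Structural features

The target is an achiral 2-arylbenzofuran: a benzofuran (ring A system) with a free hydroxyl at C6 is bonded through C2 to C1' of a pentasubstituted benzene, ring B. Ring B carries prenyl groups at C2' and C6' (both ortho to the biaryl bond), a methoxy group at C3', hydrogen at C4' and a free hydroxyl at C5'. There are no stereocentres, so none stand next to each other. The only stereochemical element on the way is olefin geometry in acyclic intermediates, and it is lost before the end. The fragile groups are the two trisubstituted prenyl olefins and the electron-rich phenols and benzofuran. Acid would cyclise the C6' prenyl group onto the C5' hydroxyl to a chroman, and hydrogenation or electrophilic oxidants would destroy the olefins. The real difficulty is ring B: it is substituted at every carbon but C4', its biaryl bond is flanked by two prenyl groups, and its two nearly symmetry-related oxygens must end as one methyl ether and one free phenol. The key step exploits this pattern: C5'(OH) ortho to C6', para to C2' and meta to C3'(OMe), with hydrogen at C4' in between. A vinylketene supplies C5', C2', C1' and C6', and an alkoxyalkyne supplies C4' and C3'.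

## Logic of the disconnections

22 is traced back to 21 by cutting only the O–CH3 bond of ring A. The ring B methyl ether stays, so the forward step must distinguish two aryl methyl ethers. It can do so because ring B of 21 already carries a free hydroxyl and reacts as a phenoxide.

21 is cut at C2'–C3', C4'–C5' and C5'–C6'. This removes ring B altogether and leaves 12 and 16. The hydroxyl oxygen then comes from the acyl carbon of 12 and the methyl ether from 16, so the two oxygens are different by origin and never need to be told apart. Atom mapping was checked: the acyl carbon of 12 becomes C5', C2 becomes C2', C3 becomes C1' and C4 becomes C6'. The C3 substituent of 12 must therefore be the 4-methylpent-3-enyl chain, one carbon longer than prenyl, and the C2 substituent must be prenyl. The forward step demands clean 1,4-elimination to 17, regioselective [2+2] to 18, and thermal passage through 19 and 20.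

16 is traced to 13 by adding back methanol and HCl across the triple bond. The forward step is a double base-induced elimination, and the demand is careful handling of a volatile product.

12 is traced through 11 to 10 by functional-group change at the acyl carbon only. The forward steps must avoid strong acid, because the two side-chain olefins are already present.

10 is cut at the C3–C4 bond, between an sp2 and an sp3 carbon, to give 7 and 8 (used as 9). This places the whole homoprenyl chain in one cheap reagent. The forward step must be a cross-coupling that tolerates an ester and a fully substituted alkenyl triflate.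

7 is traced to 6 by cutting the O–S bond, and 6 is cut at the C2–CH2 bond to give 4 and 5. Both forward steps are standard enolate chemistry of a β-keto ester that can enolise in one direction only.

4 is cut between the ketone carbon and the methylene carbon, which leads to 1 and a malonate half-ester. The forward step is a decarboxylative acylation.

## Other disconnections considered

Alternative 1: The cut is at the two aryl–CH2 bonds of the prenyl groups (C2' and C6'). Both are traced to oxygen-bound 1,1-dimethylallyl groups in the bis-ether A1, whose C4' is blocked by bromine. The forward key step is heating A1 so that two aromatic Claisen shifts give the diprenylated bromoresorcinol A2; no ring is formed.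
- In its favour: each ether oxygen has only one free ortho carbon, so the regiochemistry is fixed. The aromatic Claisen shift of reverse-prenyl ethers is a thoroughly established way to place a prenyl group ortho to a phenol, and on precedent for the bond being made this alternative is the better of the two. It also needs no volatile alkyne and no ketene.
- Against it here: both shifts must end on carbons that flank the biaryl bond, the most crowded positions of ring B. The tertiary ethers next to a bromine are awkward to make and ionise easily. The ortho-prenyl phenols formed can cyclise to chromans at the temperature of the shift.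
- The main structural weakness: ring B of A2 is symmetric and its two hydroxyls are equivalent. Methylating exactly one is statistical, and the bromine and the ring A methyl must still be removed.
- Comparison: both plans are thermal and pericyclic. The chosen plan passes through a more reactive intermediate with more side paths, but it differentiates the oxygens by construction and needs one operation after the key step where this alternative needs at least three. The number of steps before the key step is about the same.

Alternative 2: The cut is at the C2=C3 bond of the furan. The forward key step is an intramolecular reductive coupling, by low-valent titanium, of the aldehyde carbon and the ester carbonyl carbon of the aryl ester A3, which closes the furan and gives the trimethyl ether A4.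
- In its favour: it is highly convergent, since A3 is a simple ester of a ring B acid and a salicylaldehyde. The symmetry of a 3,5-dimethoxybenzoate helps when both prenyl groups are introduced. A thiolate endgame could in principle stop by itself after one of the two equivalent ring B methyl ethers, because the phenoxide formed protects the other. The overall length is therefore likely equal to or shorter than that of the chosen plan, and this is a real advantage.
- Against it here: the ester carbonyl that must couple lies between two ortho prenyl groups, so the ring closure is slow and intermolecular coupling of the aldehyde can take over. Strongly reducing, Lewis-acidic titanium species at reflux are not kind to trisubstituted olefins. The last step must remove the ring A methyl and exactly one ring B methyl in one operation, which is more delicate than the single demethylation of the chosen plan.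
- Comparison: this alternative builds the furan last on a finished ring B by single-electron chemistry. The chosen plan builds ring B last on a finished benzofuran by a pericyclic cascade, and the biaryl bond is never made under steric pressure.

Alternative 3: The cut is at C1'–C6' and C4'–C5'. The forward key step is a [4+2] cycloaddition of the 4-methoxy-2-pyrone A5 with the siloxyalkyne A6, followed by decarboxylative loss of the lactone bridge, to give the silyl ether A7.
- In its favour: ring B is built with its two oxygens already different (silyl against methyl), the same benefit as in the chosen plan, so the two are equal on this point. A5 and A6 are storable compounds, unlike a ketene, and the silyl group leaves with fluoride under very mild conditions; on handling and on this deprotection the alternative is the better. The polarity of the partners matches the required regiochemistry.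
- Against it here: the diene carries a donor at C4 and is fully substituted at C5 and C6, with the bulky benzofuranyl group on a reacting terminus. It is a poor partner for an electron-rich alkyne, and the cycloaddition can be expected to need temperatures at which siloxyalkynes rearrange. A5 needs its own multistep synthesis. The ring A methyl must still be removed afterwards, so two deprotections follow the key step.
- Comparison: both plans are cycloaddition–aromatisation sequences. The chosen plan uses a far more reactive pair (ketene and ynol ether), makes its precursor by a linear series of standard C–C bond formations, and ends with one deprotection. The total length of the alternative is similar or slightly greater.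

Key step: step 8

Assumption: methoxyacetylene is treated as too volatile and too scarce to rely on purchase, so it is made in step 7. The (2E) geometry of 10–12 is carried for definiteness but is erased when the ketene forms.

## Route

Step 1
Reactants: 1 6-methoxy-1-benzofuran-2-carboxylic acid
Product: 4 methyl 3-(6-methoxy-1-benzofuran-2-yl)-3-oxopropanoate, via acyl imidazolide 2 (not isolated), via acylmalonic half ester 3 (not isolated)
Conditions: CDI, THF, rt; then KO2CCH2CO2Me, MgCl2, THF, 50 °C; 1 M HCl work-up
Reagents that add atoms: potassium 3-methoxy-3-oxopropanoate, COC(=O)CC(=O)[O-].[K+]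
Why: Activation as the acyl imidazolide, C-acylation of the magnesium chelate of the malonate half-ester and decarboxylation on acidic work-up is the standard Masamune-type homologation of an aryl carboxylic acid to its β-keto ester; the benzofuran and the methyl ether are inert.

Step 2
Reactants: 4 methyl 3-(6-methoxy-1-benzofuran-2-yl)-3-oxopropanoate; 5 1-bromo-3-methylbut-2-ene
Product: 6 methyl 2-(6-methoxy-1-benzofuran-2-carbonyl)-5-methylhex-4-enoate (racemic)
Conditions: K2CO3, acetone, 40 °C (one equivalent of 5)
Reagents that add atoms: none
Why: The doubly stabilised enolate is alkylated at carbon by the allylic bromide in an SN2 reaction (acetoacetic ester alkylation); the weak base and one equivalent of 5 limit dialkylation, and the new stereocentre is racemic and disappears in step 3.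

Step 3
Reactants: 6 methyl 2-(6-methoxy-1-benzofuran-2-carbonyl)-5-methylhex-4-enoate
Product: 7 methyl (2Z)-3-(6-methoxy-1-benzofuran-2-yl)-2-(3-methylbut-2-en-1-yl)-3-[(trifluoromethanesulfonyl)oxy]prop-2-enoate
Conditions: NaH, CH2Cl2, 0 °C; then Tf2O, 0 °C
Reagents that add atoms: trifluoromethanesulfonic anhydride, O=S(=O)(OS(=O)(=O)C(F)(F)F)C(F)(F)F
Why: The ketone can enolise only toward C2, and O-sulfonylation of the chelated sodium enolate in a non-coordinating solvent should place the triflate cis to the ester (enol triflate formation from a β-keto ester); a geometric mixture would still serve, since this double bond is erased in step 8.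

Step 4
Reactants: 7 methyl (2Z)-3-(6-methoxy-1-benzofuran-2-yl)-2-(3-methylbut-2-en-1-yl)-3-[(trifluoromethanesulfonyl)oxy]prop-2-enoate; 8 5-bromo-2-methylpent-2-ene
Product: 10 methyl (2E)-3-(6-methoxy-1-benzofuran-2-yl)-7-methyl-2-(3-methylbut-2-en-1-yl)octa-2,6-dienoate, via Grignard reagent 9 (not isolated)
Conditions: 8, Mg, THF, rt; then 7, Fe(acac)3 (5 mol %), THF/NMP, −30 °C
Reagents that add atoms: none
Why: Iron-catalysed Kochi-type cross-coupling of alkenyl triflates with alkyl Grignard reagents is fast at low temperature, tolerates esters, is known for β-triflyloxy acrylates and proceeds with retention of olefin geometry; the homoallylic Grignard reagent is stable in its open-chain form.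

Step 5
Reactants: 10 methyl (2E)-3-(6-methoxy-1-benzofuran-2-yl)-7-methyl-2-(3-methylbut-2-en-1-yl)octa-2,6-dienoate
Product: 11 (2E)-3-(6-methoxy-1-benzofuran-2-yl)-7-methyl-2-(3-methylbut-2-en-1-yl)octa-2,6-dienoic acid
Conditions: LiOH·H2O, THF/MeOH/H2O, 60 °C; then cold 1 M HCl to pH 3
Reagents that add atoms: lithium hydroxide (hydroxide oxygen), [Li+].[OH-]
Why: Saponification by acyl–oxygen cleavage; nothing else in the molecule is base-sensitive, and a base-induced shift of the double bond out of conjugation would be harmless because the conjugated and the deconjugated acid chloride give the same ketene.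

Step 6
Reactants: 11 (2E)-3-(6-methoxy-1-benzofuran-2-yl)-7-methyl-2-(3-methylbut-2-en-1-yl)octa-2,6-dienoic acid
Product: 12 (2E)-3-(6-methoxy-1-benzofuran-2-yl)-7-methyl-2-(3-methylbut-2-en-1-yl)octa-2,6-dienoyl chloride
Conditions: 1-chloro-N,N,2-trimethylprop-1-en-1-amine (1.05 equiv), CH2Cl2, 0 °C → rt; concentrate, use crude
Reagents that add atoms: 1-chloro-N,N,2-trimethylprop-1-en-1-amine, CC(C)=C(Cl)N(C)C
Why: The α-chloroenamine (Ghosez reagent) turns even hindered acids into acid chlorides under neutral conditions, so no HCl is set free that could add to the two trisubstituted olefins; the amide co-product is inert in step 8.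

Step 7
Reactants: 13 2-chloro-1,1-dimethoxyethane
Product: 16 methoxyethyne (methoxyacetylene), via chlorovinyl ether 14 (not isolated), via sodium methoxyethynide 15 (not isolated)
Conditions: NaNH2 (3 equiv), liquid NH3, −33 °C; then cold saturated aqueous NaCl; distil cold into toluene
Reagents that add atoms: none
Why: Two successive base-induced eliminations (methanol, then HCl) and deprotonation give the sodium acetylide, and a cold aqueous quench liberates the alkyne, the classical preparation of alkoxyacetylenes; the product (b.p. near room temperature) is kept as a cold titrated toluene solution and used at once.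

Step 8
Reactants: 12 (2E)-3-(6-methoxy-1-benzofuran-2-yl)-7-methyl-2-(3-methylbut-2-en-1-yl)octa-2,6-dienoyl chloride; 16 methoxyethyne
Product: 21 3-methoxy-5-(6-methoxy-1-benzofuran-2-yl)-4,6-bis(3-methylbut-2-en-1-yl)phenol, via vinylketene 17 (not isolated), via cyclobutenone 18 (not isolated), via dienylketene 19 (not isolated), via cyclohexadienone 20 (not isolated)
Conditions: Et3N (2.5 equiv), 16 (5 equiv), toluene, sealed tube, 25 → 60 °C; then 95 °C
Reagents that add atoms: none
Why: Et3N removes a C4 hydrogen of 12 in a vinylogous 1,4-dehydrochlorination and gives vinylketene 17, the amine-mediated ketene generation long used for ketene cycloadditions. The electrophilic ketene carbonyl carbon (future C5') is attacked by the nucleophilic terminal carbon of the ynol ether (C4') and the ketene α-carbon (C2') closes onto the oxygen-bearing carbon (C3'), a polarity-controlled [2+2] that gives the 3-methoxycyclobutenone 18. On heating, reversible conrotatory four-electron opening of 18 breaks the C5'–C2' bond to give dienylketene 19, and a thermally allowed disrotatory six-electron electrocyclization joins C5' to C6' and closes ring B as dienone 20, which enolises to phenol 21 with help from the amine. The closest known reaction type is the Danheiser benzannulation of vinylketenes with alkoxyalkynes to resorcinol monoethers; only the ketene source differs from the usual cyclobutenone or diazo ketone. No stereocentre survives: the quaternary carbon of 18 and the sp3 carbon of 20 are racemic and become aromatic, and the geometry of the C3=C4 bond of 17 does not matter because either isomer of 19 can close. The step needs regioselectivity in the [2+2]; the strong polarisation of 16 secures it, places hydrogen at C4' between the oxygens, and derives the free hydroxyl from the acyl carbon and the methyl ether from the alkyne. It also needs intermolecular capture to outrun intramolecular [2+2] of the ketene with the side-chain olefin and O-acylation of the product; the excess of the highly ketenophilic alkyne, the low reactivity of a disubstituted ketene toward unactivated alkenes, and the two temperature stages (all of 12 stored as 18 before any phenol forms) are meant to secure this.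

Step 9
Reactants: 21 3-methoxy-5-(6-methoxy-1-benzofuran-2-yl)-4,6-bis(3-methylbut-2-en-1-yl)phenol
Product: 22 2-[3-hydroxy-5-methoxy-2,6-bis(3-methylbut-2-en-1-yl)phenyl]-1-benzofuran-6-ol
Conditions: NaSEt (5 equiv), DMF, 120 °C; then cold 1 M HCl to pH 5
Reagents that add atoms: none
Why: SN2 demethylation of an aryl methyl ether by thiolate; ring B is a phenoxide under the conditions, so loss of its methyl would require a resorcinolate dianion as leaving group and should not occur, while the ring A methoxy on the separate, twisted benzofuran is cleaved normally; the prenyl olefins and the benzofuran offer no electrophilic site.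

## Compound list

1 | 6-methoxy-1-benzofuran-2-carboxylic acid | COc1ccc2cc(C(=O)O)oc2c1 | starting material
2 | (1H-imidazol-1-yl)(6-methoxy-1-benzofuran-2-yl)methanone | COc1ccc2cc(C(=O)n3ccnc3)oc2c1 | intermediate (not isolated)
3 | 3-methoxy-2-(6-methoxy-1-benzofuran-2-carbonyl)-3-oxopropanoic acid (as magnesium chelate) | COC(=O)C(C(=O)O)C(=O)c1cc2ccc(OC)cc2o1 | intermediate (not isolated)
4 | methyl 3-(6-methoxy-1-benzofuran-2-yl)-3-oxopropanoate | COC(=O)CC(=O)c1cc2ccc(OC)cc2o1 | intermediate
5 | 1-bromo-3-methylbut-2-ene | CC(C)=CCBr | starting material
6 | methyl 2-(6-methoxy-1-benzofuran-2-carbonyl)-5-methylhex-4-enoate (racemic) | COC(=O)C(CC=C(C)C)C(=O)c1cc2ccc(OC)cc2o1 | intermediate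
7 | methyl (2Z)-3-(6-methoxy-1-benzofuran-2-yl)-2-(3-methylbut-2-en-1-yl)-3-[(trifluoromethanesulfonyl)oxy]prop-2-enoate | COC(=O)/C(CC=C(C)C)=C(\OS(=O)(=O)C(F)(F)F)c1cc2ccc(OC)cc2o1 | intermediate
8 | 5-bromo-2-methylpent-2-ene | CC(C)=CCCBr | starting material
9 | (4-methylpent-3-en-1-yl)magnesium bromide | CC(C)=CCC[Mg]Br | intermediate (not isolated)
10 | methyl (2E)-3-(6-methoxy-1-benzofuran-2-yl)-7-methyl-2-(3-methylbut-2-en-1-yl)octa-2,6-dienoate | COC(=O)/C(CC=C(C)C)=C(/c1cc2ccc(OC)cc2o1)CCC=C(C)C | intermediate
11 | (2E)-3-(6-methoxy-1-benzofuran-2-yl)-7-methyl-2-(3-methylbut-2-en-1-yl)octa-2,6-dienoic acid | OC(=O)/C(CC=C(C)C)=C(/c1cc2ccc(OC)cc2o1)CCC=C(C)C | intermediate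
12 | (2E)-3-(6-methoxy-1-benzofuran-2-yl)-7-methyl-2-(3-methylbut-2-en-1-yl)octa-2,6-dienoyl chloride | O=C(Cl)/C(CC=C(C)C)=C(/c1cc2ccc(OC)cc2o1)CCC=C(C)C | intermediate
13 | 2-chloro-1,1-dimethoxyethane | COC(CCl)OC | starting material
14 | 1-chloro-2-methoxyethene (geometry not defined) | COC=CCl | intermediate (not isolated)
15 | sodium 2-methoxyethyn-1-ide | [Na+].[C-]#COC | intermediate (not isolated)
16 | methoxyethyne (methoxyacetylene) | COC#C | intermediate
17 | 3-(6-methoxy-1-benzofuran-2-yl)-7-methyl-2-(3-methylbut-2-en-1-yl)octa-1,3,6-trien-1-one (C3=C4 geometry not defined) | O=C=C(CC=C(C)C)C(=CCC=C(C)C)c1cc2ccc(OC)cc2o1 | intermediate (not isolated)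
18 | 3-methoxy-4-[1-(6-methoxy-1-benzofuran-2-yl)-5-methylhexa-1,4-dien-1-yl]-4-(3-methylbut-2-en-1-yl)cyclobut-2-en-1-one (racemic) | O=C1C=C(OC)C1(CC=C(C)C)C(=CCC=C(C)C)c1cc2ccc(OC)cc2o1 | intermediate (not isolated)
19 | 3-methoxy-5-(6-methoxy-1-benzofuran-2-yl)-9-methyl-4-(3-methylbut-2-en-1-yl)deca-1,3,5,8-tetraen-1-one (geometry not defined) | O=C=CC(OC)=C(CC=C(C)C)C(=CCC=C(C)C)c1cc2ccc(OC)cc2o1 | intermediate (not isolated)
20 | 3-methoxy-5-(6-methoxy-1-benzofuran-2-yl)-4,6-bis(3-methylbut-2-en-1-yl)cyclohexa-2,4-dien-1-one (racemic) | O=C1C=C(OC)C(CC=C(C)C)=C(c2cc3ccc(OC)cc3o2)C1CC=C(C)C | intermediate (not isolated)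
21 | 3-methoxy-5-(6-methoxy-1-benzofuran-2-yl)-4,6-bis(3-methylbut-2-en-1-yl)phenol | COc1ccc2cc(-c3c(CC=C(C)C)c(OC)cc(O)c3CC=C(C)C)oc2c1 | intermediate
22 | 2-[3-hydroxy-5-methoxy-2,6-bis(3-methylbut-2-en-1-yl)phenyl]-1-benzofuran-6-ol | COc1cc(O)c(CC=C(C)C)c(-c2cc3ccc(O)cc3o2)c1CC=C(C)C | target

## Step count and least certain steps

Total step count: 9. Longest linear sequence: 8 (steps 1–6, 8 and 9); step 7 is a one-step side branch.

**Step 8 (key step).** Three processes are most likely to go wrong.
- Deprotonation at C4 of the hindered, tetrasubstituted acyl chloride may be slow, so that ketene is still being formed when phenol is already present and the phenol is O-acylated.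
- Where the new C3=C4 bond forms with the side chain cis to the ketene, the ketene can add intramolecularly to the C6=C7 olefin; this is the pathway by which terpenoid dienoyl chlorides are known to give bicyclo[3.1.1]heptenones.
- The ynol ether can be lost by protonation by the ammonium salt or by escape from the vessel.

Fallback, from 11 back to the route at 18: the dianion of 11 (LiN(i-Pr)2, 2.2 equiv, THF, −78 → 0 °C) is protonated kinetically at C2 at −78 °C to give the deconjugated 3-(6-methoxy-1-benzofuran-2-yl)-7-methyl-2-(3-methylbut-2-en-1-yl)octa-3,6-dienoic acid F1. The same α-chloroenamine converts it into the corresponding octa-3,6-dienoyl chloride F2. This chloride has an ordinary α-hydrogen, so Et3N should generate 17 at 0 °C to room temperature by simple 1,2-dehydrochlorination in the presence of 16. At that temperature only the [2+2] can follow, and 18 would be isolated. Heating purified 18 in toluene then gives 21, with no acyl chloride, amine salt or free alkyne present.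

**Step 9.** The thiolate may also attack the ring B methyl ether, or the prenyl double bonds may migrate into conjugation at the temperature needed.

Fallback, from 11 to 22: the demethylation is moved ahead of the key step, where the molecule has only one methyl ether.
- NaSEt in DMF converts 11 into (2E)-3-(6-hydroxy-1-benzofuran-2-yl)-7-methyl-2-(3-methylbut-2-en-1-yl)octa-2,6-dienoic acid F3.
- t-BuMe2SiCl and imidazole give the silyl ester silyl ether tert-butyldimethylsilyl (2E)-3-{6-[(tert-butyldimethylsilyl)oxy]-1-benzofuran-2-yl}-7-methyl-2-(3-methylbut-2-en-1-yl)octa-2,6-dienoate F4.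
- Oxalyl chloride with catalytic DMF converts the silyl ester directly, without HCl, into (2E)-3-{6-[(tert-butyldimethylsilyl)oxy]-1-benzofuran-2-yl}-7-methyl-2-(3-methylbut-2-en-1-yl)octa-2,6-dienoyl chloride F5.
- The conditions of step 8 give 5-{6-[(tert-butyldimethylsilyl)oxy]-1-benzofuran-2-yl}-3-methoxy-4,6-bis(3-methylbut-2-en-1-yl)phenol F6.
- Bu4NF in THF at 0 °C gives 22.

**Step 4.** Oxidative addition and transmetalation at the crowded, fully substituted triflate may be slow, so that attack of the Grignard reagent at sulfur (return to the β-keto ester) and homocoupling take over.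

Fallback, from 5 back to the route at 10, with the roles of the partners reversed:
- The dianion of methyl acetoacetate (NaH, then n-BuLi, THF, 0 °C) is alkylated by 5 at the terminal carbon to give methyl 7-methyl-3-oxooct-6-enoate F7.
- A second equivalent of 5 with K2CO3 in acetone gives methyl 7-methyl-2-(3-methylbut-2-en-1-yl)-3-oxooct-6-enoate F8.
- Triflation under non-chelating conditions (aqueous Me4NOH, Tf2O, hexane) gives methyl (2E)-7-methyl-2-(3-methylbut-2-en-1-yl)-3-[(trifluoromethanesulfonyl)oxy]octa-2,6-dienoate F9.
- Suzuki–Miyaura coupling with commercial (6-methoxy-1-benzofuran-2-yl)boronic acid F10 (Pd(dppf)Cl2, K3PO4, THF/H2O, 50 °C) gives 10.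

The geometric isomer of 10 would serve equally, since the geometry is erased in step 8.

**Step 5.** Hydroxide attack on the shielded ester carbonyl may be very slow, so that forcing conditions are needed.

Fallback, from 10 back to the route at 11, by a redox detour:
- i-Bu2AlH in CH2Cl2 at −78 °C gives (2E)-3-(6-methoxy-1-benzofuran-2-yl)-7-methyl-2-(3-methylbut-2-en-1-yl)octa-2,6-dien-1-ol F11.
- MnO2 in CH2Cl2 gives (2E)-3-(6-methoxy-1-benzofuran-2-yl)-7-methyl-2-(3-methylbut-2-en-1-yl)octa-2,6-dienal F12.
- Pinnick oxidation (NaClO2, NaH2PO4, a large excess of 2-methylbut-2-ene, t-BuOH/H2O) gives 11.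

## Further compounds

F1 | step 8 | 3-(6-methoxy-1-benzofuran-2-yl)-7-methyl-2-(3-methylbut-2-en-1-yl)octa-3,6-dienoic acid (racemic, C3=C4 geometry not defined) | OC(=O)C(CC=C(C)C)C(=CCC=C(C)C)c1cc2ccc(OC)cc2o1
F2 | step 8 | 3-(6-methoxy-1-benzofuran-2-yl)-7-methyl-2-(3-methylbut-2-en-1-yl)octa-3,6-dienoyl chloride (racemic, C3=C4 geometry not defined) | O=C(Cl)C(CC=C(C)C)C(=CCC=C(C)C)c1cc2ccc(OC)cc2o1
F3 | step 9 | (2E)-3-(6-hydroxy-1-benzofuran-2-yl)-7-methyl-2-(3-methylbut-2-en-1-yl)octa-2,6-dienoic acid | OC(=O)/C(CC=C(C)C)=C(/c1cc2ccc(O)cc2o1)CCC=C(C)C
F4 | step 9 | tert-butyldimethylsilyl (2E)-3-{6-[(tert-butyldimethylsilyl)oxy]-1-benzofuran-2-yl}-7-methyl-2-(3-methylbut-2-en-1-yl)octa-2,6-dienoate | CC(C)(C)[Si](C)(C)OC(=O)/C(CC=C(C)C)=C(/c1cc2ccc(O[Si](C)(C)C(C)(C)C)cc2o1)CCC=C(C)C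
F5 | step 9 | (2E)-3-{6-[(tert-butyldimethylsilyl)oxy]-1-benzofuran-2-yl}-7-methyl-2-(3-methylbut-2-en-1-yl)octa-2,6-dienoyl chloride | O=C(Cl)/C(CC=C(C)C)=C(/c1cc2ccc(O[Si](C)(C)C(C)(C)C)cc2o1)CCC=C(C)C
F6 | step 9 | 5-{6-[(tert-butyldimethylsilyl)oxy]-1-benzofuran-2-yl}-3-methoxy-4,6-bis(3-methylbut-2-en-1-yl)phenol | COc1cc(O)c(CC=C(C)C)c(-c2cc3ccc(O[Si](C)(C)C(C)(C)C)cc3o2)c1CC=C(C)C
F7 | step 4 | methyl 7-methyl-3-oxooct-6-enoate | COC(=O)CC(=O)CCC=C(C)C
F8 | step 4 | methyl 7-methyl-2-(3-methylbut-2-en-1-yl)-3-oxooct-6-enoate (racemic) | COC(=O)C(CC=C(C)C)C(=O)CCC=C(C)C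
F9 | step 4 | methyl (2E)-7-methyl-2-(3-methylbut-2-en-1-yl)-3-[(trifluoromethanesulfonyl)oxy]octa-2,6-dienoate | COC(=O)/C(CC=C(C)C)=C(/OS(=O)(=O)C(F)(F)F)CCC=C(C)C
F10 | step 4 | (6-methoxy-1-benzofuran-2-yl)boronic acid | COc1ccc2cc(B(O)O)oc2c1
F11 | step 5 | (2E)-3-(6-methoxy-1-benzofuran-2-yl)-7-methyl-2-(3-methylbut-2-en-1-yl)octa-2,6-dien-1-ol | OC/C(CC=C(C)C)=C(/c1cc2ccc(OC)cc2o1)CCC=C(C)C
F12 | step 5 | (2E)-3-(6-methoxy-1-benzofuran-2-yl)-7-methyl-2-(3-methylbut-2-en-1-yl)octa-2,6-dienal | O=C/C(CC=C(C)C)=C(/c1cc2ccc(OC)cc2o1)CCC=C(C)C
A1 | alternative 1 | 2-{4-bromo-3,5-bis[(2-methylbut-3-en-2-yl)oxy]phenyl}-6-methoxy-1-benzofuran | COc1ccc2cc(-c3cc(OC(C)(C)C=C)c(Br)c(OC(C)(C)C=C)c3)oc2c1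
A2 | alternative 1 | 2-bromo-5-(6-methoxy-1-benzofuran-2-yl)-4,6-bis(3-methylbut-2-en-1-yl)benzene-1,3-diol | COc1ccc2cc(-c3c(CC=C(C)C)c(O)c(Br)c(O)c3CC=C(C)C)oc2c1
A3 | alternative 2 | 2-formyl-5-methoxyphenyl 3,5-dimethoxy-2,6-bis(3-methylbut-2-en-1-yl)benzoate | COc1ccc(C=O)c(OC(=O)c2c(CC=C(C)C)c(OC)cc(OC)c2CC=C(C)C)c1
A4 | alternative 2 | 2-[3,5-dimethoxy-2,6-bis(3-methylbut-2-en-1-yl)phenyl]-6-methoxy-1-benzofuran | COc1ccc2cc(-c3c(CC=C(C)C)c(OC)cc(OC)c3CC=C(C)C)oc2c1
A5 | alternative 3 | 4-methoxy-6-(6-methoxy-1-benzofuran-2-yl)-5-(3-methylbut-2-en-1-yl)-2H-pyran-2-one | COc1cc(=O)oc(-c2cc3ccc(OC)cc3o2)c1CC=C(C)C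
A6 | alternative 3 | triisopropyl[(5-methylhex-4-en-1-yn-1-yl)oxy]silane | CC(C)=CCC#CO[Si](C(C)C)(C(C)C)C(C)C
A7 | alternative 3 | 6-methoxy-2-[3-methoxy-2,6-bis(3-methylbut-2-en-1-yl)-5-(triisopropylsilyloxy)phenyl]-1-benzofuran | COc1ccc2cc(-c3c(CC=C(C)C)c(OC)cc(O[Si](C(C)C)(C(C)C)C(C)C)c3CC=C(C)C)oc2c1
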